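(The numbers in the tables were generated by integration with made-up constants; scatter was added.)

2.45 mM of the midnight charge ends neither as target nor spent on protic impurity, if each protic impurity takes one starting material. Call this the shortfall S: charge, less plateau of target, less charge of protic impurity.

| flask | starting material | protic impurity | temperature | remark | time |
|---|---|---|---|---|---|
| midnight | 5 mM | 0.050 mM | 55 °C | run made earlier |  |
| noon | 5 mM | 0.20 mM | 70 °C | run made earlier |  |
| dawn | 7.5 mM | 0.10 mM | 55 °C | run made earlier |  |
| Saturday's | 5.0 mM | 0.100 mM | 80 °C |  | 5.0 min |
| Sunday's | 5.0 mM | 0.100 mM | 60 °C |  | 5.0 min |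

- midnight (time / min: target / %): 1.50: 51; 3.00: 48; 5.00: 52; 6.00: 46; 15.0: 53; 20.0: 50
- noon (time / min: target / %): 1.50: 68; 3.00: 65; 5.00: 62; 6.00: 65; 8.00: 62; 10.0: 66
- dawn (time / min: target / %): 1.50: 68; 5.00: 66; 10.0: 66; 15.0: 65; 20.0: 67

(each reading ± 2 percentage points)

- what was read earlier has a scatter of 2 percentage points, one standard deviation
- a reading or a percentage of target counts all its forms, free or not

- which flask leads in amount of target, in percent of the starting material charged ("all alike" within 1.5 percentage points) (Saturday's / Sunday's / all alike)
- how much target is there at the end, in percent of the starting material charged: Saturday's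
- how much target is there at the end, in percent of the starting material charged: Sunday's

All three runs are flat from their first reading, so their means serve as plateaus. The dawn flask, also at 55 °C, holds 7.5 mM of starting material and twice the protic impurity of the midnight flask, yet its S is 2.42 mM. Between these two flasks S stays put while the charge grows, and a reading scatters by 2 percentage points. The noon run, at 70 °C, gives a smaller S of 1.57 mM. With a constant factor per degree from the midnight S at 55 °C to the noon S at 70 °C, S is 2.11 mM at 60 °C and 1.16 mM at 80 °C, the latter hotter than any run. This shortfall frozen at its temperature carries the reckoning.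

In the first instants, the protic impurity can claim 2.00% of either charge. The middle goes unseen, since plateaus stand by 1.50 min at 55 °C. Both new flasks run hotter and are read later, so each should be at its end. There, the reckoning gives 74.7% of target for Saturday's and 55.8% for Sunday's, a gap of 19 points against a margin of 1.5 points.

The forecast differs, with all alike, 65% for Saturday's and 65% for Sunday's, on the ground of “a reversible limit near 65% that barely depends on temperature”.

Saturday's gives 75.9% and Sunday's 56.4%, so Saturday's leads.

    starting material → target, rate k1*[starting material]/(1 + ([starting material]/sat1)) (2.10 mM, k = 0.170 s⁻¹, Ea = 96.0 kJ mol⁻¹)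
    target ⇌ isomer of the product (K = 1.30, k = 0.190 s⁻¹, Ea = 76.0 kJ mol⁻¹, ΔH = −31.0 kJ mol⁻¹)
    starting material + protic impurity → quenched substrate (k = 560 L mol⁻¹ s⁻¹, Ea = 46.0 kJ mol⁻¹)
    crystals ⇌ target, rate k4*(cs4 - [target]) while solid is left; crystals form when [target] > cs4 (solubility = 1.60 mM, k = 4.30 s⁻¹)
    (constants at 60 °C)

In Sunday's, the isomer of the product holds 2.08 mM, beside S of 2.11 mM. A flask like Sunday's with 20 mM of starting material reckons to 88.9% and gives 89.1%. In Sunday's, dissolved target and isomer of the product relax by their own step with a half-life of 2.06 s, short against 5.0 min: thermodynamic control. Starting material stands at 0% in Sunday's and 0% in Saturday's. Ten times the time changes neither flask: at 50.0 min, Sunday's still holds 56.4% of target and Saturday's 75.9%.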